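## Structural features

The target is a xenicane ester built on a nine-membered carbocycle (ring A: C4a, C5, C6, C7, C8, C9, C10, C11, C11a) fused trans through the C4a–C11a bond to a 2-acetoxy-3,4-dihydro-2H-pyran (ring B: C1, O2, C3=C4, C4a, C11a). Ring A carries an exocyclic methylene at C11 (C19) and a C7–C8 epoxide with the methyl group on C7. Reading the configuration shows that the ring bonds C6–C7 and C8–C9 are cis on the oxirane, so the epoxide is the oxide of a Z-cyclononene and a Z olefin is the correct one to carry through the synthesis. C4 bears the side chain: the C12 acetoxy carbinol, C13H2 and the E-configured C14=C15 2-methyl enoate (methyl ester). Of the six stereocentres, C1 (R), C11a (R) and C4a (S) are contiguous, C7 (S) and C8 (R) lie across ring A from them, and C12 (S) is insulated from the ring stereocentres by the sp2 carbon C4. The fragile groups are the acylal at C1, the enol ether, the C12 acetate (allylic to the enol ether, hence a vinylogous acetal that ionises easily), the acid-labile epoxide and the methylene that is β,γ to C1. The real difficulty is the order of events: C7=C8 can only be oxidised while an acceptor on C4 deactivates the enol ether, and no strong acid may be used afterwards. The key step exploits the fact that C11 is a masked ketone: C11a and C4a are then its α- and β-carbons, and each carries an aldehyde-level arm (C1 on C11a; C4 with C3 and C12 on C4a), so both arms can be added trans across the enone C4a=C11a of a cyclononadienone.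

## Logic of the disconnections

**24 back to 22 (through 23).** The two acetate C–O bonds at C1 and C12 are cut, and the C1 oxygen is stored as a silyl acetal. These are the functions least able to survive hydride, oxidant or Lewis acid, so they come last. The demand on the forward step is that the lactol be unveiled without acid or strong base and that both hydroxyls be acetylated in one operation.

**22 back to 19 and 21.** The C12–C13 bond is cut. A carbinol flanked by an sp2 carbon and a γ-extended 2-methyl enoate is the retron of a vinylogous aldol addition. The whole side chain disappears and leaves a C12 aldehyde that is a vinylogous formate. The forward step must attack through the γ-carbon, give the E enoate, set C12 by the promoter and spare the epoxide.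

**19 back to 18, 17 and 16.** C12 is taken back from aldehyde to alcohol to ester, and the two C–O bonds of the epoxide are cut to the Z olefin. The epoxide is placed here because only an acceptor on C4 keeps the C3=C4 enol ether from competing. Two stereocentres vanish. The forward step needs chemoselectivity over C11=C19 and the correct π-face.

**16 back to 15 and 13.** The Si–O bond and then the O2–C1 bond are cut, so that ring B unravels to a C1 aldehyde and a C3 formyl ester, both held as dimethyl acetals in 13. Ring B and the anomeric centre are removed. The hydrolysis must be mild enough not to move C11=C19 into conjugation with C1.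

**13 back to 12.** The C11=C19 bond is cut to the ketone (Wittig retron). The ketone is what makes C11a and C4a the α- and β-carbons. The methylenation must not eliminate methanol from the β-keto acetal.

**12 back to 8, 10 and 2.** The C4a–C4 and C11a–C1 bonds are cut. A conjugate addition of an ester enolate equivalent followed by trapping of the regiodefined enolate with a formyl cation equivalent removes three stereocentres and ten carbons of functionality at once. The forward step needs enantioface control at C4a and trans trapping at C11a.

**10 back to 9, and 21 back to 20.** Each Si–O bond is cut to the parent ester. The enolisations must avoid β-elimination (9) and must take the γ-proton (20).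

**8 back to 7, 6, 4 and then 1 with 2.** The C11a=C4a olefin is cut (intramolecular Horner–Wadsworth–Emmons), then the C–P bond and the aldehyde acetal, and finally the two carbonyls are rejoined into one olefin of the cyclooctadiene. All ten carbons and the Z geometry of C7=C8 are bought in 1, and one methyl group of 1 becomes the ring carbon C11a. The demands are mono-cleavage of 1 and a nine-membered closure.

## Other disconnections considered

**Alternative 1:** The cut runs through C11a–C4a and O2–C1, so both rings open to the acyclic bis-enal A2, which already holds the epoxide, the C12 acetate and the enoate. In the forward sense a diarylprolinol silyl ether would turn the C1 enal of A2 into a dienamine (loss of a C19 proton creates the methylene), its α-carbon C11a would add to C4a of the second enal and close ring A, and the C3 enol oxygen would add to C1 to give lactol A1, one acetylation from the target.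
- In favour: two rings, the methylene and two stereocentres arise in one operation, C1 needs no protecting group, and no Lewis acid ever meets the epoxide. On these points it is better than the chosen plan.
- Against: a nine-membered Michael closure must beat oligomerisation, γ-attack of the dienamine and deprotonation at C10. The acceptor is an α-branched enal with an allylic acetate that a secondary amine can displace. C11a and C4a would have to be set in a medium-ring transition state without a close model. A2 needs its own reagent-controlled construction of the epoxide and C12 on an open chain. A1 has no acceptor on C4, so its lactol can open to a dialdehyde.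
- Comparison: structurally the alternative builds both rings in the key step, whereas the chosen plan builds none there and pays for ring A in a simple olefination. Mechanistically, aminocatalysis in a medium ring is less predictable than silylium catalysis on a preformed ring. In step economy the alternative is better after A2 but worse in reaching A2.

**Alternative 2:** The C9–C11 bond is reconnected and C19 becomes a xanthate-bearing CH2, giving the cyclopropane-fused cyclooctene A4. Bu3SnH and AIBN would generate the C19 radical, the cyclopropylcarbinyl radical would open by cleavage of C9–C11 to an allylic radical, and hydrogen transfer at C9 would give the nine-membered methylene compound A3.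
- In favour: eight-membered precursors are easier to close than nine-membered ones, the expansion and the methylene come together under neutral conditions, and the allylic stabilisation directs the ring-enlarging cleavage. It avoids a basic methylenation next to a β-keto acetal, which is a point on which it is better.
- Against: the allylic radical is delocalised over C9, C8 and C7, so hydrogen transfer at C7 would transpose the olefin and the Z geometry could scramble. A4 needs a quaternary cyclopropane carbon and the C4a/C11a stereocentres set on a bicyclic precursor. Stoichiometric tin is needed.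
- Comparison: A3 is the methyl-acetal analogue of 16, so the end game would be the same and the two plans are equal from there. Mechanistically the polar route controls the olefin position with certainty, the radical route does not. In step economy the route to A4 is expected to be clearly longer than the six steps to 12.

**Alternative 3:** The C7–C11 bond is reconnected, giving the tricyclic hydroxy tosylate A6 (five- and six-membered carbocycles plus ring B). KOtBu would form the C11 alkoxide, which fragments (Grob) with cleavage of C7–C11 and C8–O to the Z-cyclononenone A5.
- In favour: the fragmentation is the classical way into nine-membered rings, it is stereospecific, and it pays the ring strain in the fragmentation itself. In reliability of forming ring A it is better than a nine-membered olefination.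
- Against: A6 needs six stereocentres, including a quaternary C7 and a tosylate set anti-periplanar to C7–C11 with the relative configuration that gives Z. A5 is a β-keto acetal exposed to alkoxide, so epimerisation at C11a or β-elimination can follow. The route to A6 is long.
- Comparison: A5 is the ring-closed counterpart of 12 and would join the chosen end game after methylenation, so the plans are equal there. Mechanistically the olefin geometry comes from sp3 stereochemistry that must first be built, whereas the chosen plan buys it with 1. In step economy the chosen plan is shorter.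

Key step: step 6

Remark 1: commercial 1 contains the 1,6-dimethyl isomer, which would put the ring methyl on C8; 1 is taken as the fractionated, isomerically pure 1,5-compound.
Remark 2: the catalyst antipode for step 6 is not assigned in advance. The antipode of the chiral promoter in step 14 is written provisionally from the usual models; the mirror-image promoter is used if the sense of induction is the opposite.
Remark 3: 15 to 23 are drawn as the 1,11a-trans anomers; the cis anomers converge in step 15, where the lactol equilibrates.

Step 1
Reactants: 1 (1Z,5Z)-1,5-dimethylcycloocta-1,5-diene; 2 trimethyl orthoformate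
Product: 4 (Z)-9,9-dimethoxy-6-methylnon-5-en-2-one, via keto aldehyde 3 (not isolated)
Conditions: O3 (0.9 equiv), CH2Cl2/MeOH, −78 °C; Me2S, −78 °C → rt; then 2, CeCl3·7H2O (cat.), rt
Reagents that add atoms: ozone, [O-][O+]=O
Why: A substoichiometric charge of ozone cleaves one of the two equivalent trisubstituted olefins (ozonolysis with reductive work-up) and leaves the other with its ring-derived Z geometry. CeCl3-catalysed acetalisation with the orthoformate takes the aldehyde and not the methyl ketone.

Step 2
Reactants: 4 (Z)-9,9-dimethoxy-6-methylnon-5-en-2-one
Product: 6 diethyl [(Z)-9,9-dimethoxy-6-methyl-2-oxonon-5-en-1-yl]phosphonate, via keto phosphonite 5 (not isolated)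
Conditions: LiN(iPr)2, THF, −78 °C; ClP(OEt)2, −78 → 0 °C; air, rt
Reagents that add atoms: diethyl chlorophosphite, CCOP(Cl)OCC; dioxygen, O=O
Why: Kinetic deprotonation takes the methyl group of the methyl ketone, the soft trivalent phosphorus chloride is attacked through carbon, and air oxidises the phosphonite to the β-keto phosphonate (enolate phosphinylation–oxidation). Any internal regioisomer cannot close to 8 and is removed by chromatography.

Step 3
Reactants: 6 diethyl [(Z)-9,9-dimethoxy-6-methyl-2-oxonon-5-en-1-yl]phosphonate
Product: 7 diethyl [(Z)-6-methyl-2,9-dioxonon-5-en-1-yl]phosphonate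
Conditions: AcOH/THF/H2O (3:1:1), rt
Reagents that add atoms: water, O
Why: Acid-catalysed acetal hydrolysis; the weak acid frees the aldehyde far faster than it can hydrate the trisubstituted olefin, and the keto phosphonate is inert.

Step 4
Reactants: 7 diethyl [(Z)-6-methyl-2,9-dioxonon-5-en-1-yl]phosphonate
Product: 8 (2Z,6Z)-6-methylcyclonona-2,6-dien-1-one
Conditions: LiCl, iPr2NEt, MeCN (2 mM, slow addition), rt → 50 °C
Reagents that add atoms: none
Why: Intramolecular Horner–Wadsworth–Emmons olefination under Masamune–Roush conditions at high dilution; only the phosphonate carbon is deprotonated by the mild base, so the nine-membered ring is the only aldol-type closure open. The ring size allows only the Z enone, and the Z olefin of the tether brings the two ends together.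

Step 5
Reactants: 9 methyl 3,3-dimethoxypropanoate
Product: 10 (Z)-trimethyl[(1,3,3-trimethoxyprop-1-en-1-yl)oxy]silane
Conditions: LiN(iPr)2, THF, −78 °C; Me3SiCl, −78 °C → rt; non-aqueous work-up, distillation
Reagents that add atoms: chlorotrimethylsilane, C[Si](C)(C)Cl
Why: Kinetic ester enolisation and O-silylation give the silyl ketene acetal; the low temperature and immediate silylation keep the lithium enolate from losing methoxide. The geometry is drawn Z but either isomer serves, because C4 later becomes sp2.

Step 6
Reactants: 8 (2Z,6Z)-6-methylcyclonona-2,6-dien-1-one; 10 (Z)-trimethyl[(1,3,3-trimethoxyprop-1-en-1-yl)oxy]silane; 2 trimethyl orthoformate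
Product: 12 methyl (2S)-2-[(1S,2S,6Z)-2-(dimethoxymethyl)-7-methyl-3-oxocyclonon-6-en-1-yl]-3,3-dimethoxypropanoate, via enol silane 11 (not isolated)
Conditions: 3,3'-bis[3,5-bis(trifluoromethyl)phenyl]-1,1'-binaphthyl-2,2'-disulfonimide (5 mol %, enantiomer selected to give 4aS), Et2O, −78 → −40 °C; then 2, Me3SiOTf (10 mol %), CH2Cl2, −78 °C; Et3N quench
Reagents that add atoms: none
Why: The disulfonimide is silylated by 10 to an N-silyl imide that acts as a silylium-type Lewis acid; it silylates the carbonyl oxygen of 8, the ketene acetal attacks the β-carbon C4a inside the chiral ion pair (C4a–C4 bond), and silicon is passed on, so that 11 forms as the C11=C11a enol silane only. Added 2 is then ionised by Me3SiOTf to the dimethoxycarbenium ion, which alkylates C11a of 11 (C11a–C1 bond) with loss of Me3SiOMe. The closest known reaction type is the catalytic asymmetric Mukaiyama–Michael addition of silyl ketene acetals to cyclic enones with alkylation of the enol silane by an orthoester in the same flask; the nine-membered dienone is a new substrate for it. No ring is closed, so no mode of closure arises. C4a is set by the chiral counter-anion, which leaves one face of the silylated enone open (4aS); C11a is set by the substrate, the carbenium ion approaching anti to the new C4a substituent (trans; 11aS by CIP, the spatial arrangement of 11aR in the target); C4 needs no control because it becomes sp2 in step 8. The step needs 1,4- over 1,2-addition (soft ketene acetal, silicon on oxygen), a regiodefined enolate (silicon transfer without a proton source, hence no drift towards C10) and no reaction of 10 with 2 (2 is added only after 8 is consumed). The isolated Z-C7=C8 olefin is not an acceptor and stays untouched. The amine quench at −78 °C keeps the β-keto acetal from losing methanol.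

Step 7
Reactants: 12 methyl (2S)-2-[(1S,2S,6Z)-2-(dimethoxymethyl)-7-methyl-3-oxocyclonon-6-en-1-yl]-3,3-dimethoxypropanoate
Product: 13 methyl (2S)-2-[(1S,2R,6Z)-2-(dimethoxymethyl)-7-methyl-3-methylidenecyclonon-6-en-1-yl]-3,3-dimethoxypropanoate
Conditions: Ph3PCH3Br, KOtBu, THF, 0 °C → rt
Reagents that add atoms: methyltriphenylphosphonium bromide, C[P+](c1ccccc1)(c1ccccc1)c1ccccc1.[Br-]
Why: Wittig methylenation of the C11 ketone; addition of the ylide should outrun enolisation at the hindered C11a, and the trans arrangement is the more stable one in any case. Should the ester α-proton be removed with loss of methoxide, the resulting β-methoxyacrylate is at the same oxidation level and is expected to converge on 15 in step 8.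

Step 8
Reactants: 13 methyl (2S)-2-[(1S,2R,6Z)-2-(dimethoxymethyl)-7-methyl-3-methylidenecyclonon-6-en-1-yl]-3,3-dimethoxypropanoate
Product: 15 methyl (4aS,7Z,11aR)-1-hydroxy-7-methyl-11-methylidene-1,4a,5,6,9,10,11,11a-octahydrocyclonona[c]pyran-4-carboxylate, via dialdehyde 14 (not isolated)
Conditions: AcOH/THF/H2O (3:1:1), 45 °C
Reagents that add atoms: water, O
Why: Hydrolysis of both acetals frees the C1 aldehyde and the C3 formyl ester, whose enol hydroxyl adds to C1 to close ring B as a six-membered hemiacetal, as in iridoid and secoiridoid aglycones. The weak acid leaves both olefins alone, and the ring closure removes the β,γ-unsaturated aldehyde before it can conjugate.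

Step 9
Reactants: 15 methyl (4aS,7Z,11aR)-1-hydroxy-7-methyl-11-methylidene-1,4a,5,6,9,10,11,11a-octahydrocyclonona[c]pyran-4-carboxylate
Product: 16 1-O-tert-butyldimethylsilyl ether of 15
Conditions: tBuMe2SiCl, imidazole, DMF, rt
Reagents that add atoms: tert-butylchlorodimethylsilane, CC(C)(C)[Si](C)(C)Cl
Why: Silylation of the lactol hydroxyl gives a silyl acetal that withstands peracid, hydride, MnO2 and a boron Lewis acid at −78 °C and is later removed by fluoride without acid. A methyl acetal is avoided because its hydrolysis at the end would endanger the epoxide and the C12 acetate.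

Step 10
Reactants: 16 1-O-tert-butyldimethylsilyl ether of 15
Product: 17 (7S,8R)-7,8-epoxide of 16
Conditions: mCPBA (1.05 equiv), NaHCO3, CH2Cl2, −20 → 0 °C
Reagents that add atoms: 3-chloroperbenzoic acid, OOC(=O)c1cccc(Cl)c1
Why: Prilezhaev epoxidation of the most electron-rich olefin; C11=C19 is only 1,1-disubstituted and C3=C4 is deactivated by the ester. Syn addition keeps C6 and C9 cis, and peripheral attack on the face anti to the C4a–C4 bond (syn to H-4a) is expected to give 7S,8R.

Step 11
Reactants: 17 (7S,8R)-7,8-epoxide of 16
Product: 18 C12 primary alcohol (4-hydroxymethyl compound) from 17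
Conditions: iBu2AlH (2.5 equiv), CH2Cl2, −78 °C; aq. KNaC4H4O6
Reagents that add atoms: none
Why: 1,2-Reduction of the β-alkoxyacrylate ester by iBu2AlH; the trisubstituted epoxide and the silyl acetal are inert at −78 °C.

Step 12
Reactants: 18 C12 primary alcohol (4-hydroxymethyl compound) from 17
Product: 19 C12 aldehyde (4-formyl compound)
Conditions: MnO2, CH2Cl2, rt
Reagents that add atoms: none
Why: MnO2 oxidises the allylic alcohol under neutral conditions to the vinylogous formate, which again deactivates the enol ether and avoids acid on the labile alcohol.

Step 13
Reactants: 20 methyl tiglate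
Product: 21 tert-butyl[(1-methoxy-2-methylbuta-1,3-dien-1-yl)oxy]dimethylsilane (E/Z mixture usable)
Conditions: LiN(iPr)2, THF/DMPU, −78 °C; tBuMe2SiCl, −78 °C → rt
Reagents that add atoms: tert-butylchlorodimethylsilane, CC(C)(C)[Si](C)(C)Cl
Why: γ-Deprotonation of the enoate and O-silylation give the silyl dienolate; DMPU suppresses conjugate addition of the amide.

Step 14
Reactants: 19 C12 aldehyde (4-formyl compound); 21 tert-butyl[(1-methoxy-2-methylbuta-1,3-dien-1-yl)oxy]dimethylsilane
Product: 22 (12S)-alcohol: methyl (2E,5S)-5-hydroxy-2-methylpent-2-enoate carrying at C5 the ring system of 19 (C1 silyl acetal and epoxide retained)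
Conditions: (R)-4-(1H-indol-3-ylmethyl)-2-phenyl-3-tosyl-1,3,2-oxazaborolidin-5-one (preformed, from N-tosyl-D-tryptophan), iPrOH, EtCN, −78 °C
Reagents that add atoms: none
Why: Vinylogous Mukaiyama aldol addition promoted by a chiral oxazaborolidinone (Kiyooka type): the open transition state and the α-methyl group direct attack through the γ-carbon and give the E enoate. The promoter shields one face of the bound aldehyde so that addition to the Si face gives 12S, and isopropanol takes up the silyl group.

Step 15
Reactants: 22 (12S)-alcohol
Product: 24 target, (1R,4aS,7S,8R,11aR,12S)-1,12-diacetate, via diol lactol 23 (not isolated)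
Conditions: Bu4NF, AcOH, THF, 0 °C; then Ac2O, pyridine, DMAP, 0 °C
Reagents that add atoms: acetic anhydride, CC(=O)OC(C)=O
Why: Buffered fluoride cleaves the anomeric silyl ether without acid or strong base, and DMAP-catalysed acetylation then esterifies the C12 hydroxyl and the lactol. The lactol anomers equilibrate, and the equatorial hydroxyl trans to the C11a–C11 bond is acylated faster, which gives the 1R acetate.

## Compound list

1 | (1Z,5Z)-1,5-dimethylcycloocta-1,5-diene | C/C1=C/CC/C(C)=C\CC1 | starting material
2 | trimethyl orthoformate | COC(OC)OC | starting material
3 | (Z)-4-methyl-8-oxonon-4-enal | O=CCC/C(C)=C\CCC(C)=O | intermediate (not isolated)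
4 | (Z)-9,9-dimethoxy-6-methylnon-5-en-2-one | CC(=O)CC/C=C(C)\CCC(OC)OC | intermediate
5 | diethyl [(Z)-9,9-dimethoxy-6-methyl-2-oxonon-5-en-1-yl]phosphonite | CCOP(OCC)CC(=O)CC/C=C(C)\CCC(OC)OC | intermediate (not isolated)
6 | diethyl [(Z)-9,9-dimethoxy-6-methyl-2-oxonon-5-en-1-yl]phosphonate | CCOP(=O)(OCC)CC(=O)CC/C=C(C)\CCC(OC)OC | intermediate
7 | diethyl [(Z)-6-methyl-2,9-dioxonon-5-en-1-yl]phosphonate | CCOP(=O)(OCC)CC(=O)CC/C=C(C)\CCC=O | intermediate
8 | (2Z,6Z)-6-methylcyclonona-2,6-dien-1-one | O=C1/C=C\CC/C(C)=C\CC1 | intermediate
9 | methyl 3,3-dimethoxypropanoate | COC(CC(=O)OC)OC | starting material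
10 | (Z)-trimethyl[(1,3,3-trimethoxyprop-1-en-1-yl)oxy]silane | COC(OC)/C=C(/OC)O[Si](C)(C)C | intermediate
11 | C11 trimethylsilyl enol ether (C11=C11a, ring-cis) of the 4aS Michael adduct | C[Si](C)(C)O/C1=C/[C@@H]([C@H](C(=O)OC)C(OC)OC)CC/C(C)=C\CC1 | intermediate (not isolated)
12 | methyl (2S)-2-[(1S,2S,6Z)-2-(dimethoxymethyl)-7-methyl-3-oxocyclonon-6-en-1-yl]-3,3-dimethoxypropanoate (C4 epimer equally usable) | O=C1CC/C=C(C)\CC[C@H]([C@H](C(=O)OC)C(OC)OC)[C@H]1C(OC)OC | intermediate
13 | methyl (2S)-2-[(1S,2R,6Z)-2-(dimethoxymethyl)-7-methyl-3-methylidenecyclonon-6-en-1-yl]-3,3-dimethoxypropanoate | C=C1CC/C=C(C)\CC[C@H]([C@H](C(=O)OC)C(OC)OC)[C@H]1C(OC)OC | intermediate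
14 | open dialdehyde: C1 aldehyde and C3 formyl ester on the methylidene cyclononene (C4 enolisable) | C=C1CC/C=C(C)\CC[C@H](C(C=O)C(=O)OC)[C@H]1C=O | intermediate (not isolated)
15 | methyl (4aS,7Z,11aR)-1-hydroxy-7-methyl-11-methylidene-1,4a,5,6,9,10,11,11a-octahydrocyclonona[c]pyran-4-carboxylate (1,11a-trans anomer drawn) | C=C1CC/C=C(C)\CC[C@@H]2C(C(=O)OC)=CO[C@H](O)[C@@H]12 | intermediate
16 | 1-O-tert-butyldimethylsilyl ether of 15 | C=C1CC/C=C(C)\CC[C@@H]2C(C(=O)OC)=CO[C@H](O[Si](C)(C)C(C)(C)C)[C@@H]12 | intermediate
17 | (7S,8R)-7,8-epoxide of 16 | C=C1CC[C@H]2O[C@@]2(C)CC[C@@H]2C(C(=O)OC)=CO[C@H](O[Si](C)(C)C(C)(C)C)[C@@H]12 | intermediate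
18 | C12 primary alcohol (4-hydroxymethyl compound) from 17 | C=C1CC[C@H]2O[C@@]2(C)CC[C@@H]2C(CO)=CO[C@H](O[Si](C)(C)C(C)(C)C)[C@@H]12 | intermediate
19 | C12 aldehyde (4-formyl compound) | C=C1CC[C@H]2O[C@@]2(C)CC[C@@H]2C(C=O)=CO[C@H](O[Si](C)(C)C(C)(C)C)[C@@H]12 | intermediate
20 | methyl tiglate, methyl (E)-2-methylbut-2-enoate | C/C=C(\C)C(=O)OC | starting material
21 | tert-butyl[(1-methoxy-2-methylbuta-1,3-dien-1-yl)oxy]dimethylsilane (ketene acetal geometry not defined) | C=CC(C)=C(OC)O[Si](C)(C)C(C)(C)C | intermediate
22 | (12S)-alcohol with E enoate side chain, C1 silyl acetal, 7,8-epoxide | C=C1CC[C@H]2O[C@@]2(C)CC[C@@H]2C([C@H](C/C=C(\C)C(=O)OC)O)=CO[C@H](O[Si](C)(C)C(C)(C)C)[C@@H]12 | intermediate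
23 | C1 lactol, C12 alcohol (1,12-bis-deacetyl target) | C=C1CC[C@H]2O[C@@]2(C)CC[C@@H]2C([C@H](C/C=C(\C)C(=O)OC)O)=CO[C@H](O)[C@@H]12 | intermediate (not isolated)
24 | target, (1R,4aS,7S,8R,11aR,12S)-1,12-diacetate | C=C1CC[C@H]2O[C@@]2(C)CC[C@@H]2C([C@H](C/C=C(\C)C(=O)OC)OC(C)=O)=CO[C@H](OC(C)=O)[C@@H]12 | target

## Step count and least certain steps

Total: 15 steps, including the two one-step preparations of the silyl nucleophiles (steps 5 and 13). Longest linear sequence: 13 steps (steps 1–4, 6–12, 14 and 15).

**Step 6 (key step).** The ketene acetal may destroy itself by silylium-induced loss of methoxide, turnover may be slow because the Z-enone of the nine-membered ring is twisted out of conjugation, the catalyst pocket may discriminate the enone faces poorly, or the trans relationship may erode if the enol silane is protonated before it is trapped. The fallback sets out from 8, 10 and 2 and returns at 12. The same two bonds are made with an achiral silyl Lewis acid (Me3SiOTf, catalytic, CH2Cl2, −78 °C; Mukaiyama–Michael addition, then orthoformate alkylation). This gives 12 as a racemate with its enantiomer, methyl (2R)-2-[(1R,2R,6Z)-2-(dimethoxymethyl)-7-methyl-3-oxocyclonon-6-en-1-yl]-3,3-dimethoxypropanoate F1. The enantiomers are separated by preparative chromatography on a chiral stationary phase, and 12 continues with step 7.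

**Step 4.** Intermolecular olefination to cyclic dimers and oligomers may outrun the nine-membered closure. The fallback sets out from 3 (isolated after the Me2S reduction of step 1, before 2 is added) and returns at 8. Aldehyde-selective Wittig methylenation (Ph3P=CH2, THF, −78 → 0 °C) gives (Z)-6-methyldeca-5,9-dien-2-one F2. Kinetic enolisation and dimethylmethyleneammonium iodide give the Mannich base (Z)-1-(dimethylamino)-7-methylundeca-6,10-dien-3-one F3. Methylation with MeI and elimination with NaHCO3 give the vinyl ketone (Z)-7-methylundeca-1,6,10-trien-3-one F4. Ring-closing metathesis with the second-generation Hoveyda–Grubbs catalyst in dilute toluene at 80 °C then closes the enone of 8 with loss of ethylene.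

**Step 10.** The peracid may attack both faces of the flexible ring, or mainly the wrong one, and may begin to oxidise C11=C19. The fallback sets out from 16 and returns at 17, and applies if the peracid favours the face opposite to the one needed. NBS in THF/H2O at 0 °C forms the bromonium ion on that more accessible face, and water opens it at C7 from the other side to give the (7S,8S)-8-bromo-7-hydroxy compound F5. K2CO3 in MeOH then closes the epoxide with inversion at C8, which places the oxygen on the face that the direct epoxidation missed.

**Step 14.** The boron Lewis acid may open or rearrange the epoxide, the new C12–O bond (a vinylogous acetal) may ionise and eliminate, the dienolate may react through its α-carbon, and facial control may be weak. The fallback sets out from 19 and returns at 22. Allylation with (−)-B-allyldiisopinocampheylborane (from (+)-α-pinene; Et2O, −78 °C; ethanolamine work-up), which adds to the Si face without a Lewis acid, gives the (12S)-homoallylic alcohol F6. Cross-metathesis with methyl methacrylate (second-generation Hoveyda–Grubbs catalyst, CH2Cl2, 40 °C) then installs the E 2-methyl enoate of 22.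

**Step 15.** The unprotected lactol 23 has no acceptor on C4 and may open to the 1,5-dialdehyde, which can undergo retro-aldol cleavage or β-elimination at C12; both anomeric acetates may also form. The fallback sets out from 19 and returns at 24. The silyl group is exchanged for acetate at the aldehyde stage, where the lactol is stabilised as a vinylogous acid derivative (Bu4NF, AcOH, THF; then Ac2O, pyridine), giving the 1-O-acetyl aldehyde F7. The vinylogous aldol addition of step 14 with 21 gives the 1-O-acetyl (12S)-alcohol F8, and acetylation (Ac2O, DMAP) gives 24.

## Further compounds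

F1 | step 6 | enantiomer of 12, methyl (2R)-2-[(1R,2R,6Z)-2-(dimethoxymethyl)-7-methyl-3-oxocyclonon-6-en-1-yl]-3,3-dimethoxypropanoate | O=C1CC/C=C(C)\CC[C@@H]([C@@H](C(=O)OC)C(OC)OC)[C@@H]1C(OC)OC
F2 | step 4 | (Z)-6-methyldeca-5,9-dien-2-one | C=CCC/C(C)=C\CCC(C)=O
F3 | step 4 | (Z)-1-(dimethylamino)-7-methylundeca-6,10-dien-3-one | CN(C)CCC(=O)CC/C=C(C)\CCC=C
F4 | step 4 | (Z)-7-methylundeca-1,6,10-trien-3-one | C=CC(=O)CC/C=C(C)\CCC=C
F5 | step 10 | (7S,8S)-8-bromo-7-hydroxy compound from 16 (bromohydrin) | C=C1CC[C@H](Br)[C@@](C)(O)CC[C@@H]2C(C(=O)OC)=CO[C@H](O[Si](C)(C)C(C)(C)C)[C@@H]12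
F6 | step 14 | (12S)-homoallylic alcohol from 19 | C=C1CC[C@H]2O[C@@]2(C)CC[C@@H]2C([C@H](CC=C)O)=CO[C@H](O[Si](C)(C)C(C)(C)C)[C@@H]12
F7 | step 15 | 1-O-acetyl C12 aldehyde | C=C1CC[C@H]2O[C@@]2(C)CC[C@@H]2C(C=O)=CO[C@H](OC(C)=O)[C@@H]12
F8 | step 15 | 1-O-acetyl (12S)-alcohol | C=C1CC[C@H]2O[C@@]2(C)CC[C@@H]2C([C@H](C/C=C(\C)C(=O)OC)O)=CO[C@H](OC(C)=O)[C@@H]12
A1 | alternative 1 | C1 lactol of the target (1-O-deacetyl compound) | C=C1CC[C@H]2O[C@@]2(C)CC[C@@H]2C([C@H](C/C=C(\C)C(=O)OC)OC(C)=O)=CO[C@H](O)[C@@H]12
A2 | alternative 1 | acyclic bis-enal with epoxide, C12 acetate and enoate | O=C/C=C(\C)CC[C@H]1O[C@@]1(C)CC/C=C(/C=O)[C@H](C/C=C(\C)C(=O)OC)OC(C)=O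
A3 | alternative 2 | Z-cyclononene with C11 methylene fused to the 1-methoxy-dihydropyran-4-carboxylate | C=C1CC/C=C(C)\CC[C@@H]2C(C(=O)OC)=CO[C@H](OC)[C@@H]12
A4 | alternative 2 | cyclopropane-fused cyclooctene with C19 xanthate (either cyclopropane diastereomer; C9 and C11 not specified) | CSC(=S)OCC12CC1/C=C(C)\CC[C@@H]1C(C(=O)OC)=CO[C@H](OC)[C@@H]21
A5 | alternative 3 | Z-cyclononenone fused to the 1-methoxy-dihydropyran-4-carboxylate | O=C1CC/C=C(C)\CC[C@@H]2C(C(=O)OC)=CO[C@H](OC)[C@@H]12
A6 | alternative 3 | tricyclic C11 hydroxy C8 tosylate (C7, C8 and C11 not specified; tosylate anti-periplanar to C7–C11) | Cc1ccc(S(=O)(=O)OC2CCC3(O)[C@@H]4[C@@H](OC)OC=C(C(=O)OC)[C@H]4CCC23C)cc1
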